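The data come from a simulation with constants of no real substance; noise was put on by code.

In a one-step world, where G meets E on Q and Q stays as charged, the slope of X falls with c_G·c_E and with nothing else.

in all of them: G 18 mM; Q 90 µM
- west: E 45 mM; temperature 70 °C; the very flask that is asked about, followed so far
- south-east: E 30 mM; temperature 65 °C; run made earlier
- flask: E 45.0 mM; temperature 70 °C; time 5.0 d

west run (percent of the G charged)

| time / d | X / % | G / % |
|---|---|---|
| 0.417 | 6.0 | 69.7 |
| 0.833 | 8.7 | 67.6 |
| 1.25 | 11.5 | 64.1 |
| 2.50 | 15.0 | 60.3 |
| 5.00 | 16.5 | 56.1 |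

south-east run (percent of the G charged)

| time / h | X / % | G / % |
|---|---|---|
| 4.00 | 1.6 | 75.8 |
| 8.00 | 1.5 | 72.8 |
| 15.0 | 3.9 | 70.6 |
| 25.0 | 5.0 | 70.1 |
| 50.0 | 9.5 | 65.3 |

(standard deviation of a reading: 0.5 percentage points)

- green: at 5.0 d raise the temperature by 15 K, then wait 2.5 d
- violet: at 5.0 d take out 90% of the X then present, then wait 2.5 d
- red: at 5.0 d add Q, 100% of the amount charged, then wait 2.5 d
- amber: at 5.0 d add E, 100% of the amount charged, then wait 2.5 d
- ochre: change nothing and wait 2.5 d more

- X, in percent of the G first charged, at 5.0 d
- what to do for the largest gain in X; "none" if nothing gains more than 2 percentage points (green / violet / red / amber / ochre / none)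
- X present, with what was taken out counted in, in percent of the G first charged, after green
- X present, with what was taken out counted in, in percent of the G first charged, after violet

- X that was removed still counts
- additions bring no volume worth counting

The west run is the asked flask, followed so far. Up to its first reading, X rises at 2.59 mM d⁻¹, but between its last two readings it rises at 0.108 mM d⁻¹, far slower. Over that span c_G keeps a factor of 0.805. The X made, 2.97 mM, is small beside the 45.0 mM of E, so at one E per X, c_E stays close to its charge. The one-step world therefore fails in this flask. Two accounts of the stall stand open, an equilibrium and a loss of working Q, and this reckoning commits to the loss.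

The last reading, 16.5%, then counts as the level, and it amounts to 33.0 X per Q charged. This is the capacity of Q, the turnover number. The starting slope meets that level at the knee, 1.15 d, and the reading at 1.25 d already stands at 0.697 of the level.

If working Q decays exponentially with that time constant, the capacity unused at 5.0 d is 0.21 percentage points, less than the margin of 2 points. With capacity taken as unchanged by heat or by removing X, green and violet both end near 16.7%. Fresh Q brings new capacity, 16 points, which exceeds the margin and fits within the 56.1% of G still present. So this reckoning says 16.5% now, and red.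

The forecast gives 16.8%, red, 17.3% after green and 17.2% after violet, somewhat above this reckoning on both options, and holds that “fresh Q should restart X”.

The flask gives 17.5%.

    G + Q ⇌ Q + J (K = 0.370, k = 52.0 M⁻¹ min⁻¹, Ea = 67.0 kJ mol⁻¹, ΔH = 2.00 kJ mol⁻¹)
    Q + J ⇌ Z (K = 120 M⁻¹, k = 220 M⁻¹ min⁻¹, Ea = 43.0 kJ mol⁻¹, ΔH = −10.0 kJ mol⁻¹)
    E + Z → Q + X (k = 1.30 M⁻¹ min⁻¹, Ea = 82.0 kJ mol⁻¹)
    E + Q → L (k = 0.0170 M⁻¹ min⁻¹, Ea = 82.0 kJ mol⁻¹)
    G + E → D (k = 3.20 × 10⁻⁴ M⁻¹ min⁻¹, Ea = 99.0 kJ mol⁻¹)
    (constants at 70 °C)

The best choice is red, and at 5.00 d the catalyst charged to this flask stands as 2.06% Q, 0.886% Z and 97.1% L. By 5.0 d this flask has made 35.0 X per Q charged. Added Q gains 12 points in 2.5 d, against the 16 points reckoned, while green gives 17.9% and violet 17.9%. For the neighbour flask charged with 0.36 mM of Q, the capacity 33.0 reckons 66.0%, and at 5.0 d that flask gives 54.7% with 30.7% of G remaining.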